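**Plan**

- Locants (eudesmanolide numbering of the target, used throughout): C1 ketone; bridgeheads C2 (H) and C5; C3=C4(Me); C10(Me); ring B = C5–C6–C7–C8–C9–C10; lactone = O–C6, C7, C11(Me), C12(=O); C1′H2 (on C5) and C2′H (on C2, carries the 6-methylhepta-1,5-dien-2-yl chain) are the myrcene carbons.
- Retrosynthesis: (i) C11 epimer; (ii) C6–C7 and O–C12 are cut together, because a γ-lactone fused on the C6–C7 edge of cyclohexane ring B is the retron of an aldehyde/enoate ketyl–olefin coupling, and the rigid bicyclo[2.2.2]octenone (C1, C2, C3, C4, C5, C10, C1′, C2′) holds the aldehyde carbon C6 (on C5) and the enoate arm (on C10) gauche; (iii) C7=C11 (Wittig), C10–C9 (enolate alkylation), C10–O (ketol reduction); (iv) C2–C2′ and C5–C1′ ([4+2] of an o-quinol with myrcene); (v) C10–O (dearomatisation of a 2-methylphenol).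
- Forward: phenol → ring A as a 6-hydroxy-2,4-dienone → bicyclo[2.2.2]octenone by intermolecular Diels–Alder with myrcene → quaternary C10 with the C9–C7 arm → ring B closed last through C6–C7, its alkoxide closing the lactone C–O bond in the same operation.
- Stereochemistry: absolute configuration from the enantioselective hydroxylative dearomatisation (C10 carbinol), relayed to C2, C5 and C2′ by the syn-to-oxygen, ortho, endo cycloaddition; C10 from alkylation on the alkene-bridge face; C6 and C7 from the single chair that the bicycle allows in the ring-B closure; C11 by equilibration.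

Key step: step 11

Remark: the (S)-iodane of step 5 is assumed to deliver the (6S)-quinol (its antipode is used if the sense is opposite); it is a known type of reagent, made beforehand from (S)-tert-leucinol and 2-iodobenzoyl chloride (oxazoline formation, then dimethyldioxirane), and is treated as a reagent, not as a route step.

**Step 1**
Reactants: 1 methyl 3-hydroxy-2-methylbenzoate
Product: 2 methyl 6-bromo-3-hydroxy-2-methylbenzoate
Conditions: NBS (1.05 equiv), MeCN, −20 → 0 °C
Reagents that add atoms: N-bromosuccinimide, O=C1CCC(=O)N1Br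
Why: Electrophilic aromatic bromination of a phenol with NBS in MeCN should go para to the hydroxyl (C6), the activated position that is not flanked by the ring methyl group.

**Step 2**
Reactants: 2 methyl 6-bromo-3-hydroxy-2-methylbenzoate; 3 methylboronic acid
Product: 4 methyl 3-hydroxy-2,6-dimethylbenzoate
Conditions: Pd(dppf)Cl2 (5 mol %), K2CO3 (3 equiv), dioxane/H2O, 100 °C
Reagents that add atoms: methylboronic acid 3, CB(O)O
Why: Suzuki–Miyaura methylation of the aryl bromide tolerates the free phenol, and the di-ortho-substituted methyl ester should resist hydrolysis.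

**Step 3**
Reactants: 4 methyl 3-hydroxy-2,6-dimethylbenzoate
Product: 5 3-(hydroxymethyl)-2,4-dimethylphenol
Conditions: LiAlH4 (2.5 equiv), THF, 0 → 65 °C; Fieser work-up
Reagents that add atoms: none
Why: Lithium aluminium hydride reduction of the hindered aryl ester gives the benzylic alcohol while the phenoxide is inert.

**Step 4**
Reactants: 5 3-(hydroxymethyl)-2,4-dimethylphenol
Product: 7 3-{[(tert-butyldimethylsilyl)oxy]methyl}-2,4-dimethylphenol, via bis-silyl ether 6 (not isolated)
Conditions: TBSCl (2.3 equiv), imidazole (2.5 equiv), DMF, 23 °C; then K2CO3 (0.5 equiv), MeOH, 23 °C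
Reagents that add atoms: tert-butyldimethylsilyl chloride, CC(C)(C)[Si](C)(C)Cl
Why: Silylation of both hydroxyls followed by selective base methanolysis of the aryl silyl ether (phenoxide is the better leaving group) leaves the alkyl TBS ether.

**Step 5**
Reactants: 7 3-{[(tert-butyldimethylsilyl)oxy]methyl}-2,4-dimethylphenol; 8 myrcene
Product: 10 3-hydroxy-3,5-dimethyl-4-{[(tert-butyldimethylsilyl)oxy]methyl}-7-(6-methylhepta-1,5-dien-2-yl)bicyclo[2.2.2]oct-5-en-2-one (3-OH syn to the C7–C8 bridge; C7 chain syn to the C5=C6 bridge), via o-quinol 9 (not isolated)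
Conditions: (S)-4-tert-butyl-2-(2-iodylphenyl)-4,5-dihydrooxazole (1.2 equiv), THF, −40 → 0 °C; then H2O (5 equiv), 8 (10 equiv), 0 → 45 °C
Reagents that add atoms: (S)-4-tert-butyl-2-(2-iodylphenyl)-4,5-dihydro-1,3-oxazole, CC(C)(C)[C@H]1COC(=N1)c1ccccc1I(=O)=O; myrcene 8, C=CC(=C)CCC=C(C)C
Why: Hydroxylative phenol dearomatisation by a chiral λ5-iodane (oxygen transfer from the aryloxy-iodane to the methyl-bearing ortho carbon) sets C10 as the (6S)-quinol, which then undergoes an inverse-electron-demand Diels–Alder reaction with the monosubstituted vinyl group of myrcene (CH2 terminus to the δ-carbon C5, endo, on the face of the C10 hydroxyl), fixing C2, C5 and C2′, while the tetrasubstituted C4=C5 bond should suppress quinol dimerisation.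

**Step 6**
Reactants: 10 bicyclic ketol
Product: 11 3,5-dimethyl-4-{[(tert-butyldimethylsilyl)oxy]methyl}-7-(6-methylhepta-1,5-dien-2-yl)bicyclo[2.2.2]oct-5-en-2-one (C10 epimers)
Conditions: SmI2 (3 equiv), THF/MeOH 10:1, −78 → 0 °C
Reagents that add atoms: none
Why: SmI2 reduction of an α-hydroxy ketone cleaves the C10–O bond through the samarium enolate, which is protonated to the α-methyl ketone; the C10 configuration does not matter because step 7 re-planarises it, and the isolated alkenes and silyl ether are inert.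

**Step 7**
Reactants: 11 α-methyl ketone; 12 2-(2-bromoethyl)-1,3-dioxolane
Product: 13 3-[2-(1,3-dioxolan-2-yl)ethyl]-3,5-dimethyl-4-{[(tert-butyldimethylsilyl)oxy]methyl}-7-(6-methylhepta-1,5-dien-2-yl)bicyclo[2.2.2]oct-5-en-2-one (new chain syn to the C5=C6 bridge)
Conditions: KHMDS (1.3 equiv), THF, −78 → 0 °C; DMPU (4 equiv), 12 (3 equiv), TBAI (0.2 equiv), 0 → 23 °C
Reagents that add atoms: 2-(2-bromoethyl)-1,3-dioxolane 12, BrCCC1OCCO1
Why: Only C10 can enolise (C2 is a bridgehead), and SN2 enolate alkylation should occur on the face syn to the C3=C4 alkene bridge, since the other face is shielded by the inward C–H bonds of C1′ and C2′; this places C9 syn to the alkene and the C10 methyl syn to the ethano bridge, as in the target.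

**Step 8**
Reactants: 13 acetal silyl ether
Product: 14 3-[4-(hydroxymethyl)-3,5-dimethyl-7-(6-methylhepta-1,5-dien-2-yl)-2-oxobicyclo[2.2.2]oct-5-en-3-yl]propanal
Conditions: 2 M aq. HCl/THF 1:3, 23 °C
Reagents that add atoms: water, O
Why: Acid hydrolysis removes the dioxolane and the primary TBS ether in one operation, and the tri- and 1,1-disubstituted alkenes should tolerate dilute aqueous acid at room temperature.

**Step 9**
Reactants: 14 hydroxy aldehyde; 15 ethyl 2-(triphenyl-λ5-phosphanylidene)propanoate
Product: 16 ethyl (E)-5-[4-(hydroxymethyl)-3,5-dimethyl-7-(6-methylhepta-1,5-dien-2-yl)-2-oxobicyclo[2.2.2]oct-5-en-3-yl]-2-methylpent-2-enoate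
Conditions: 15 (1.5 equiv), CH2Cl2, 23 → 40 °C
Reagents that add atoms: ethyl 2-(triphenyl-λ5-phosphanylidene)propanoate 15, CCOC(=O)C(C)=P(c1ccccc1)(c1ccccc1)c1ccccc1
Why: Wittig olefination with a stabilised ylide reacts only with the unhindered aldehyde (the C1 ketone lies between a quaternary carbon and a bridgehead) and should give the (E)-trisubstituted enoate.

**Step 10**
Reactants: 16 hydroxy enoate
Product: 17 ethyl (E)-5-[4-formyl-3,5-dimethyl-7-(6-methylhepta-1,5-dien-2-yl)-2-oxobicyclo[2.2.2]oct-5-en-3-yl]-2-methylpent-2-enoate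
Conditions: Dess–Martin periodinane (1.3 equiv), CH2Cl2, 0 → 23 °C
Reagents that add atoms: none
Why: Dess–Martin oxidation converts the neopentyl primary alcohol into the non-enolisable C6 aldehyde under neutral conditions that leave the alkenes and enoate untouched.

**Step 11**
Reactants: 17 aldehyde enoate
Product: 19 target lactone as a mixture of C11 epimers, via hydroxy ester 18 (not isolated)
Conditions: SmI2 (2.5 equiv), t-BuOH (2.5 equiv), THF (0.01 M), −78 → 23 °C; then PPTS (0.1 equiv), toluene, 50 °C
Reagents that add atoms: none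
Why: SmI2 transfers one electron to the C6 aldehyde and the samarium(III) ketyl adds to C7, the β-carbon of the (E)-enoate, after which a second electron gives the samarium ester enolate that t-BuOH protonates at C11. The closest known reaction type is the SmI2 aldehyde–enoate ketyl–olefin reductive cyclisation with lactonisation of the γ-hydroxy ester. Ring B closes in the 6-exo-trig radical mode through C6–C7 as the last ring of the carbon skeleton, and the C6 alkoxide then closes the γ-lactone by 5-exo-trig acyl substitution at C12 with loss of ethanol. C6 and C7 are controlled by the bicyclo[2.2.2]octenone, which holds C6 (on bridgehead C5) and C9 (on C10, syn to the alkene bridge) gauche so that only one chair is available; in it the O–Sm group and the enoate sit equatorial and anti, the O–Sm group avoiding the axial C10 methyl, which should give H6/H7 trans-diaxial and hence the trans-fused lactone. C11 is not controlled here and is corrected in step 12. The step needs aldehyde-over-ketone and cyclisation-over-dimerisation selectivity, which the much greater hindrance of the C1 ketone, the low temperature without HMPA and the high dilution should secure.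

**Step 12**
Reactants: 19 lactone (C11 epimers)
Product: 20 CNP0385704.1 (target, 11S)
Conditions: t-BuOK (0.2 equiv), t-BuOH/THF 1:4, 23 °C
Reagents that add atoms: none
Why: Base-mediated enolisation and reprotonation of the lactone α-carbon (thermodynamic epimerisation) should converge on the epimer with the C11 methyl trans to C8 (all-trans trisubstituted butyrolactone); the C1 ketone has no α-hydrogen that can be removed.

**Compound list**

1 | methyl 3-hydroxy-2-methylbenzoate | COC(=O)c1cccc(O)c1C | starting material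
2 | methyl 6-bromo-3-hydroxy-2-methylbenzoate | COC(=O)c1c(Br)ccc(O)c1C | intermediate
3 | methylboronic acid | CB(O)O | starting material
4 | methyl 3-hydroxy-2,6-dimethylbenzoate | COC(=O)c1c(C)ccc(O)c1C | intermediate
5 | 3-(hydroxymethyl)-2,4-dimethylphenol | OCc1c(C)ccc(O)c1C | intermediate
6 | bis-TBS ether of 5 (aryl and benzylic oxygen silylated) | CC(C)(C)[Si](C)(C)OCc1c(C)ccc(O[Si](C)(C)C(C)(C)C)c1C | intermediate (not isolated)
7 | 3-{[(tert-butyldimethylsilyl)oxy]methyl}-2,4-dimethylphenol | CC(C)(C)[Si](C)(C)OCc1c(C)ccc(O)c1C | intermediate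
8 | myrcene (7-methyl-3-methylideneocta-1,6-diene) | C=CC(=C)CCC=C(C)C | starting material
9 | (6S)-5-{[(tert-butyldimethylsilyl)oxy]methyl}-6-hydroxy-4,6-dimethylcyclohexa-2,4-dien-1-one | O=C1C=CC(C)=C(CO[Si](C)(C)C(C)(C)C)[C@@]1(O)C | intermediate (not isolated)
10 | 3-hydroxy-3,5-dimethyl-4-{[(tert-butyldimethylsilyl)oxy]methyl}-7-(6-methylhepta-1,5-dien-2-yl)bicyclo[2.2.2]oct-5-en-2-one; 3-OH syn to the C7–C8 bridge, C7 chain syn to the C5=C6 bridge | C=C(CCC=C(C)C)[C@H]1C[C@@]2(CO[Si](C)(C)C(C)(C)C)C(C)=C[C@@H]1C(=O)[C@]2(O)C | intermediate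
11 | 3,5-dimethyl-4-{[(tert-butyldimethylsilyl)oxy]methyl}-7-(6-methylhepta-1,5-dien-2-yl)bicyclo[2.2.2]oct-5-en-2-one, both epimers at C3 (= C10) | C=C(CCC=C(C)C)[C@H]1C[C@@]2(CO[Si](C)(C)C(C)(C)C)C(C)=C[C@@H]1C(=O)C2C | intermediate
12 | 2-(2-bromoethyl)-1,3-dioxolane | BrCCC1OCCO1 | starting material
13 | 3-[2-(1,3-dioxolan-2-yl)ethyl]-3,5-dimethyl-4-{[(tert-butyldimethylsilyl)oxy]methyl}-7-(6-methylhepta-1,5-dien-2-yl)bicyclo[2.2.2]oct-5-en-2-one; dioxolanylethyl chain syn to the C5=C6 bridge | C=C(CCC=C(C)C)[C@H]1C[C@@]2(CO[Si](C)(C)C(C)(C)C)C(C)=C[C@@H]1C(=O)[C@]2(C)CCC1OCCO1 | intermediate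
14 | 3-[4-(hydroxymethyl)-3,5-dimethyl-7-(6-methylhepta-1,5-dien-2-yl)-2-oxobicyclo[2.2.2]oct-5-en-3-yl]propanal | C=C(CCC=C(C)C)[C@H]1C[C@@]2(CO)C(C)=C[C@@H]1C(=O)[C@]2(C)CCC=O | intermediate
15 | ethyl 2-(triphenyl-λ5-phosphanylidene)propanoate | CCOC(=O)C(C)=P(c1ccccc1)(c1ccccc1)c1ccccc1 | starting material
16 | ethyl (E)-5-[4-(hydroxymethyl)-3,5-dimethyl-7-(6-methylhepta-1,5-dien-2-yl)-2-oxobicyclo[2.2.2]oct-5-en-3-yl]-2-methylpent-2-enoate | C=C(CCC=C(C)C)[C@H]1C[C@@]2(CO)C(C)=C[C@@H]1C(=O)[C@]2(C)CC/C=C(\C)C(=O)OCC | intermediate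
17 | ethyl (E)-5-[4-formyl-3,5-dimethyl-7-(6-methylhepta-1,5-dien-2-yl)-2-oxobicyclo[2.2.2]oct-5-en-3-yl]-2-methylpent-2-enoate | C=C(CCC=C(C)C)[C@H]1C[C@@]2(C=O)C(C)=C[C@@H]1C(=O)[C@]2(C)CC/C=C(\C)C(=O)OCC | intermediate
18 | ring-B-closed hydroxy ester: ethyl 2-(6-hydroxy tricycle-7-yl)propanoate, 6-OH and C7 side chain trans-diequatorial, C11 epimers | C=C(CCC=C(C)C)[C@H]1C[C@@]23C(C)=C[C@@H]1C(=O)[C@]2(C)CC[C@@H](C(C)C(=O)OCC)[C@@H]3O | intermediate (not isolated)
19 | target lactone as a mixture of C11 epimers | C=C(CCC=C(C)C)[C@H]1C[C@@]23C(C)=C[C@@H]1C(=O)[C@]2(C)CC[C@H]1C(C)C(=O)O[C@@H]13 | intermediate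
20 | CNP0385704.1 | C=C(CCC=C(C)C)[C@H]1C[C@@]23C(C)=C[C@@H]1C(=O)[C@]2(C)CC[C@H]1[C@H](C)C(=O)O[C@@H]13 | target

**Step count and risks**

Total step count: 12. Longest linear sequence: 12 steps (1 → 20).

Steps most likely to fail:

1. Step 5. Oxygen transfer may go to the unsubstituted ortho carbon (leading to an o-quinone), enantioinduction by the iodane may be poor, and quinol self-dimerisation or reaction at the 1,1-disubstituted double bond of myrcene may compete with the intended cycloaddition. The fallback replaces enantioselective oxidation by a resolution through a covalent chiral carboxylate and sets out from 7. A Wessely-type ortho-acyloxylation with Pb(OAc)4 that has been exchanged with excess (S)-2-methoxy-2-phenylacetic acid (CH2Cl2, 0 °C) gives both C10 epimers of the quinol ester. The (6S)-quinol ester F1 is separated by chromatography or crystallisation and heated with myrcene (toluene, 60 °C) to the acyloxy adduct F2, the dienophile again adding on the face of the oxygen substituent. SmI2 cleavage of the α-acyloxy ketone under the conditions of step 6 brings the route back at 11.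

2. Step 11. The C1 ketone may be reduced or enter pinacol coupling, the ketyl may add through a non-chair arrangement so that C6/C7 selectivity erodes, and the trans hydroxy ester may lactonise incompletely. The fallback closes the same bond by a polar allylsilane addition and sets out from 14. Horner–Wadsworth–Emmons reaction with ethyl 2-(diethoxyphosphoryl)-3-(trimethylsilyl)propanoate (NaH, THF) gives the 2-(silylmethyl)enoate F6, and Dess–Martin oxidation gives the aldehyde F7. Intramolecular Hosomi–Sakurai addition (BF3·OEt2, CH2Cl2, −78 °C), with lactonisation of the resulting alkoxide, should give the trans-fused α-methylene lactone F8 through the same chair. Conjugate reduction with [(Ph3P)CuH]6 (benzene/H2O), which spares isolated alkenes and the hindered ketone, brings the route back at 19, followed by step 12.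

3. Step 7. The hindered tetrasubstituted enolate may eliminate HBr from the β-branched bromide instead of substituting it, O-alkylation may compete, and facial selectivity may leak. The fallback uses a small allylic electrophile and a chemoselective hydroboration and sets out from 11. KHMDS and allyl bromide (THF, −78 → 0 °C) give the allyl ketone F3 with the same facial bias. Disiamylborane (THF, 0 °C; then NaBO3), which selects the monosubstituted terminal alkene over the 1,1-disubstituted and trisubstituted ones, gives the primary alcohol F4. Dess–Martin oxidation gives the silyl ether aldehyde F5, and 2 M aq. HCl/THF removes the TBS group to bring the route back at 14.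

**Further compounds**

F1 | step 5 | (1S)-2-{[(tert-butyldimethylsilyl)oxy]methyl}-1,3-dimethyl-6-oxocyclohexa-2,4-dien-1-yl (2S)-2-methoxy-2-phenylacetate | O=C1C=CC(C)=C(CO[Si](C)(C)C(C)(C)C)[C@@]1(OC(=O)[C@@H](OC)c1ccccc1)C
F2 | step 5 | 3,5-dimethyl-4-{[(tert-butyldimethylsilyl)oxy]methyl}-7-(6-methylhepta-1,5-dien-2-yl)-2-oxobicyclo[2.2.2]oct-5-en-3-yl (2S)-2-methoxy-2-phenylacetate, acyloxy group syn to the C7–C8 bridge | C=C(CCC=C(C)C)[C@H]1C[C@@]2(CO[Si](C)(C)C(C)(C)C)C(C)=C[C@@H]1C(=O)[C@]2(OC(=O)[C@@H](OC)c1ccccc1)C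
F3 | step 7 | 3-allyl-3,5-dimethyl-4-{[(tert-butyldimethylsilyl)oxy]methyl}-7-(6-methylhepta-1,5-dien-2-yl)bicyclo[2.2.2]oct-5-en-2-one, allyl syn to the C5=C6 bridge | C=C(CCC=C(C)C)[C@H]1C[C@@]2(CO[Si](C)(C)C(C)(C)C)C(C)=C[C@@H]1C(=O)[C@]2(C)CC=C
F4 | step 7 | 3-(3-hydroxypropyl)-3,5-dimethyl-4-{[(tert-butyldimethylsilyl)oxy]methyl}-7-(6-methylhepta-1,5-dien-2-yl)bicyclo[2.2.2]oct-5-en-2-one | C=C(CCC=C(C)C)[C@H]1C[C@@]2(CO[Si](C)(C)C(C)(C)C)C(C)=C[C@@H]1C(=O)[C@]2(C)CCCO
F5 | step 7 | 3-[3,5-dimethyl-4-{[(tert-butyldimethylsilyl)oxy]methyl}-7-(6-methylhepta-1,5-dien-2-yl)-2-oxobicyclo[2.2.2]oct-5-en-3-yl]propanal | C=C(CCC=C(C)C)[C@H]1C[C@@]2(CO[Si](C)(C)C(C)(C)C)C(C)=C[C@@H]1C(=O)[C@]2(C)CCC=O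
F6 | step 11 | ethyl 5-[4-(hydroxymethyl)-3,5-dimethyl-7-(6-methylhepta-1,5-dien-2-yl)-2-oxobicyclo[2.2.2]oct-5-en-3-yl]-2-[(trimethylsilyl)methyl]pent-2-enoate (E/Z mixture) | C=C(CCC=C(C)C)[C@H]1C[C@@]2(CO)C(C)=C[C@@H]1C(=O)[C@]2(C)CCC=C(C[Si](C)(C)C)C(=O)OCC
F7 | step 11 | ethyl 5-[4-formyl-3,5-dimethyl-7-(6-methylhepta-1,5-dien-2-yl)-2-oxobicyclo[2.2.2]oct-5-en-3-yl]-2-[(trimethylsilyl)methyl]pent-2-enoate (E/Z mixture) | C=C(CCC=C(C)C)[C@H]1C[C@@]2(C=O)C(C)=C[C@@H]1C(=O)[C@]2(C)CCC=C(C[Si](C)(C)C)C(=O)OCC
F8 | step 11 | 11,13-didehydro analogue of the target (trans-fused α-methylene-γ-lactone) | C=C(CCC=C(C)C)[C@H]1C[C@@]23C(C)=C[C@@H]1C(=O)[C@]2(C)CC[C@H]1C(=C)C(=O)O[C@@H]13
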